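The mono adduct was what I wanted, and it stood between substrate and bis adduct.

    substrate + reagent ⇌ mono adduct (K1 = 670 L mol⁻¹, k1 = 0.0437 L mol⁻¹ min⁻¹, Ea1 = 66.0 kJ mol⁻¹, ΔH1 = −14.0 kJ mol⁻¹)
    substrate + reagent → other mono adduct (k2 = 0.00431 L mol⁻¹ min⁻¹, Ea2 = 73.0 kJ mol⁻¹)
    reagent + mono adduct → bis adduct (k3 = 0.0109 L mol⁻¹ min⁻¹, Ea3 = 92.0 kJ mol⁻¹)
    reagent + other mono adduct → bis adduct (k4 = 0.0269 L mol⁻¹ min⁻¹, Ea4 = 89.0 kJ mol⁻¹)
    (constants at 60 °C)

in all of them: substrate 42 mM; reagent 1.10 equiv; time 3.0 d
- north-east: temperature 80 °C
- north: temperature 60 °C
- east: temperature 20 °C
- west: temperature 40 °C

- at 60 °C the constants are as listed, elsewhere as the activation energies and enthalpies make them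

1. the best flask by amount of mono adduct, in percent of the substrate charged; "all alike" if 1.5 percentage points covers them all (north-east / north / east / west / all alike)
2. amount of mono adduct at the end, in percent of the substrate charged, north-east
3. amount of mono adduct at the end, in percent of the substrate charged, north
4. amount of mono adduct at the end, in percent of the substrate charged, east
5. amount of mono adduct at the end, in percent of the substrate charged, west

I reckoned in fractions of the charge. For each step I took a clock: its constant at the flask's temperature, times the substrate charge, times the time. In west, step 1 had 1.73, step 2 0.145 and step 3 0.237.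

I carried one quantity, r, a selectivity factor: the step 3 clock over the summed clocks of steps 1 and 2. In west it was 0.126. The symmetric case, r of one, was the zero of my scale. Step 3 catches step 1 at 117.8 °C, hotter than any flask here.

Reagent multiplies both additions, so it cancels from their ratio. Let a be the fraction of substrate left and s the share of first addition going by step 1, in west 0.923. Integration then gives mono adduct = s(a^r − a)/(one − r). This curve has no undoing in it, so I expected it to serve while substrate fell.

Next I needed a. With equal charges, a is one over one plus the summed clock, which gave 34.8% in west. But reagent stood at 1.10 equiv. With the excess e, a = e/((one + e)exp(e × clock) − one), which gave 30.6%. So I committed west to 58.6%.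

East had clock 0.329 and r 0.0648, so a was 73.1% and mono adduct 24.8%. North had clock 8.71 and r 0.227, so a was 6.14% and mono adduct 55.3%. North-east had clock 34.0 and r 0.381, so a was 0.311% and mono adduct 15.6%.

In my reckoning west stood highest. I trusted the hot flasks less. My a counted no reagent for step 3, yet the north-east step 3 clock, 13.0, stood above the excess of 0.100.

The forecast named west, with 18% in north-east, 50% in north, 24.6% in east and 56% in west, holding that in north and north-east “the second addition uses up the small reagent excess”. Its west and north lay below mine, and its north-east above mine.

The simulation gave west, with 20.7% in north-east, 50.2% in north, 24.8% in east and 56.6% in west. West led north by 6.4 percentage points, and the forecast held.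

I reforged the weak link by replacing my a with the reading. With west's 33.0%, the curve returned 57.0% against 56.6%. With north-east's 33.9%, the curve returned 46.9% against 20.7%, and substrate there had risen from 29.5% at 1.50 d. The north-east run without step 3 gave 62.7%, and the one without the undoing gave 49.4%, against 20.7%. In north-east step 3 was the largest single effect, the undoing a part.

West read at 12 d kept its temperature, so r stayed 0.126, and with its substrate of 17.0% the curve gave 66.5%. The computed mono adduct there was 62.4%.

(The constants were chosen freely; no experiment stands behind them.)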